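**Plan**

- Ring lettering: A is the benzene ring, B the five-membered lactam, C the pyrazinone. The last retrosynthetic cuts are the O–benzyl bond of a 4-methoxybenzyl (PMB) lactim ether on ring C and the two C–H bonds across an exocyclic C3=CH alkene.
- Ring B is then opened at N1–C2 and C2–C3. The lactam carbonyl C2 lies between the aniline nitrogen N1 and C3, so it can be CO inserted between the NH2 group and the ring-bound alkyne carbon of a 2-(pyrazinylethynyl)-6-prenylaniline.
- The alkyne is cut at both of its C(sp)–C(sp2) bonds (two Sonogashira couplings). The C7–prenyl bond goes back to an N-(1,1-dimethylallyl)aniline (aza-Claisen), and ring C goes back to 3-methylpyrazin-2(1H)-one by two brominations, a methoxylation and O-benzylation.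
- Forward: rings A and C are bought. The aniline arm (steps 1–5) and the pyrazine arm (steps 6–9) are joined at the alkyne (step 10), and ring B is closed by carbonylation (step 11).
- Stereochemistry: the only stereocentre, C3 (S), comes from rhodium-catalysed asymmetric hydrogenation of the (E)-alkene (step 12), whose geometry follows from syn hydropalladation. The final deprotection (step 13) is acidic and cold so that the base-labile C3–H centre is kept.

Key step: step 11

Remark: C3 of the target is S (C2 > C3a > CH2 > H), which corresponds to delivery of hydrogen to the Re face of C3 of the alkene. The sense of induction of a rhodium bisphosphine on this alkene cannot be taken from a close analogue, so the (S,S) ligand is written for Re-face delivery and its mirror image is to be used if a first run shows the opposite sense.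

**Route**

Step 1
Reactants: 1 2-bromoaniline; 2 3-chloro-3-methylbut-1-yne
Product: 3 2-bromo-N-(2-methylbut-3-yn-2-yl)aniline
Conditions: CuCl (10 mol%), Et3N (1.5 equiv), THF, 0 °C to rt
Reagents that add atoms: none
Why: Copper-catalysed propargylic amination of a tertiary propargylic chloride (through a copper acetylide/allenylidene) is the established way to put a 1,1-dimethylpropargyl group on an aniline nitrogen, and the aryl bromide is inert to CuCl at room temperature.

Step 2
Reactants: 3 2-bromo-N-(2-methylbut-3-yn-2-yl)aniline
Product: 4 2-bromo-N-(2-methylbut-3-en-2-yl)aniline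
Conditions: H2 (1 atm), Pd/CaCO3 poisoned with Pb(OAc)2 (Lindlar catalyst), quinoline, EtOAc, rt
Reagents that add atoms: none
Why: Lindlar semihydrogenation of a terminal alkyne should stop at the alkene, and the aryl bromide (chosen over the iodide for this reason) should not be hydrogenolysed on the poisoned catalyst.

Step 3
Reactants: 4 2-bromo-N-(2-methylbut-3-en-2-yl)aniline
Product: 6 2-bromo-6-(3-methylbut-2-en-1-yl)aniline, via cyclohexadienimine 5 (not isolated)
Conditions: TsOH·H2O (20 mol%), MeCN/H2O (10:1), 80 °C
Reagents that add atoms: none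
Why: Acid-catalysed aromatic aza-Claisen rearrangement, a charge-accelerated [3,3] shift of the N-protonated 1,1-dimethylallyl aniline to the only free ortho carbon, inverts the allyl unit to the linear prenyl group, and the dienimine 5 rearomatises by tautomerisation.

Step 4
Reactants: 6 2-bromo-6-(3-methylbut-2-en-1-yl)aniline; 7 ethynyltrimethylsilane
Product: 8 2-(3-methylbut-2-en-1-yl)-6-[(trimethylsilyl)ethynyl]aniline
Conditions: PdCl2(PPh3)2 (5 mol%), CuI (5 mol%), Et3N, 80 °C, sealed tube
Reagents that add atoms: none
Why: Sonogashira coupling of ortho-bromoanilines with a silyl-capped acetylene is routine at this temperature, the free amine and the trisubstituted alkene being spectators and the silyl cap preventing double coupling.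

Step 5
Reactants: 8 2-(3-methylbut-2-en-1-yl)-6-[(trimethylsilyl)ethynyl]aniline
Product: 9 2-ethynyl-6-(3-methylbut-2-en-1-yl)aniline
Conditions: K2CO3 (0.2 equiv), MeOH, rt
Reagents that add atoms: none
Why: Base-catalysed methanolysis of the C(sp)–Si bond (protodesilylation) frees the terminal alkyne without touching the amine or the alkene.

Step 6
Reactants: 10 3-methylpyrazin-2(1H)-one
Product: 11 5-bromo-3-methylpyrazin-2(1H)-one
Conditions: NBS (1.05 equiv), DMF, 0 °C to rt
Reagents that add atoms: N-bromosuccinimide, O=C1CCC(=O)N1Br
Why: Electrophilic bromination of a pyrazin-2(1H)-one goes to C5, the β-carbon of the N1–C6=C5 enamide unit.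

Step 7
Reactants: 11 5-bromo-3-methylpyrazin-2(1H)-one
Product: 12 5-methoxy-3-methylpyrazin-2(1H)-one
Conditions: NaOMe (5 equiv), CuBr (20 mol%), MeOH/DMF, 110 °C, sealed, under Ar; then AcOH to pH 6
Reagents that add atoms: sodium methoxide, C[O-].[Na+]
Why: Ullmann-type copper-catalysed methoxylation of a heteroaryl bromide next to a ring nitrogen, run on the sodium salt of the lactam in the way bromophenols are methoxylated, should replace the C5 bromine by methoxide.

Step 8
Reactants: 12 5-methoxy-3-methylpyrazin-2(1H)-one
Product: 13 6-bromo-5-methoxy-3-methylpyrazin-2(1H)-one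
Conditions: NBS (1.0 equiv), DMF, 0 °C, dark
Reagents that add atoms: N-bromosuccinimide, O=C1CCC(=O)N1Br
Why: Electrophilic bromination should take the only ring C–H, C6, which is the β-carbon of the C5 enol ether, and it is done before the PMB group is introduced so that no anisole ring competes.

Step 9
Reactants: 13 6-bromo-5-methoxy-3-methylpyrazin-2(1H)-one
Product: 14 2-bromo-3-methoxy-6-[(4-methoxybenzyl)oxy]-5-methylpyrazine
Conditions: 4-methoxybenzyl chloride (1.2 equiv), Ag2CO3 (0.6 equiv), toluene, 60 °C, dark
Reagents that add atoms: 4-methoxybenzyl chloride, COc1ccc(CCl)cc1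
Why: Silver-assisted alkylation of an ambident 2-pyridone-type lactam goes to oxygen, and the C6 bromine beside N1 adds a steric bias against N-alkylation.

Step 10
Reactants: 9 2-ethynyl-6-(3-methylbut-2-en-1-yl)aniline; 14 2-bromo-3-methoxy-6-[(4-methoxybenzyl)oxy]-5-methylpyrazine
Product: 15 2-{[3-methoxy-6-(4-methoxybenzyloxy)-5-methylpyrazin-2-yl]ethynyl}-6-(3-methylbut-2-en-1-yl)aniline
Conditions: PdCl2(PPh3)2 (3 mol%), CuI (5 mol%), Et3N/THF (1:2), 50 °C, degassed
Reagents that add atoms: none
Why: Sonogashira coupling of a terminal arylalkyne with an α-bromoazine, which adds readily to zerovalent palladium, is standard for making 2-(heteroarylethynyl)anilines, and the mild temperature should avoid cyclisation to the indole.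

Step 11
Reactants: 15 2-{[3-methoxy-6-(4-methoxybenzyloxy)-5-methylpyrazin-2-yl]ethynyl}-6-(3-methylbut-2-en-1-yl)aniline; 16 carbon monoxide
Product: 17 (E)-3-{[3-methoxy-6-(4-methoxybenzyloxy)-5-methylpyrazin-2-yl]methylidene}-7-(3-methylbut-2-en-1-yl)indolin-2-one
Conditions: Pd(OAc)2 (5 mol%), 1,4-bis(diphenylphosphino)butane (10 mol%), pyridinium p-toluenesulfonate (20 mol%), CO (20 bar), THF, 80 °C, dark; catalyst pre-reduced under CO before 15 is added
Reagents that add atoms: none
Why: Zerovalent palladium formed from Pd(OAc)2 and the bisphosphine is protonated by the pyridinium salt to a palladium hydride that adds syn across the alkyne with the metal held on the ring-bound carbon (future C3) in a five-membered chelate to the aniline nitrogen, CO inserts into that C–Pd bond (C2–C3), and the amine displaces palladium from the acyl carbon (N1–C2). The closest known reaction type is the palladium-catalysed hydrocarbonylative cyclisation (cyclocarbonylation) of 2-alkynylanilines to 3-alkylidene oxindoles, an intramolecular hydroaminocarbonylation of an alkyne. Ring B closes as a five-membered lactam by 5-exo-trig acyl substitution at the acylpalladium carbon, equivalent to C–N reductive elimination from a six-membered amido–acyl palladacycle. No stereocentre is formed, and the alkene geometry follows from syn addition of H and Pd, which leaves the pyrazinyl group trans to the carbonyl (E). The step needs palladation at C3 and not at the pyrazine-bound carbon, and carbonylation and not amine attack on the alkyne: hydropalladation is reversible and only the C3-palladated isomer has the amine within reach of the acyl group, since the regioisomeric acyl sits trans to the aminoaryl ring and cannot close to the quinolin-2-one, while a phosphine-bound hydride under CO, with no free divalent palladium salt and no base, disfavours aminopalladation to the 2-pyrazinylindole. The buffered weak acid should spare the acid-labile PMB lactim ether, and the trisubstituted prenyl alkene is too hindered to insert into the hydride.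

Step 12
Reactants: 17 (E)-3-{[3-methoxy-6-(4-methoxybenzyloxy)-5-methylpyrazin-2-yl]methylidene}-7-(3-methylbut-2-en-1-yl)indolin-2-one
Product: 18 (S)-3-{[3-methoxy-6-(4-methoxybenzyloxy)-5-methylpyrazin-2-yl]methyl}-7-(3-methylbut-2-en-1-yl)indolin-2-one
Conditions: [Rh(cod)2]BF4 (2 mol%), (S,S)-Ph-BPE (1,2-bis[(2S,5S)-2,5-diphenylphospholan-1-yl]ethane, 2.2 mol%), H2 (20 bar), CH2Cl2, 25 °C, dark
Reagents that add atoms: none
Why: Asymmetric hydrogenation of an α-alkylidene lactam with a cationic rhodium bisphosphine, in which the alkene binds with help from the lactam carbonyl or the twisted pyrazine N1 and the chiral ligand directs syn addition of H2 to the Re face of C3 to set the S centre, while the isolated prenyl alkene has no coordinating group and should survive and the neutral, base-free medium should not enolise the new C3–H.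

Step 13
Reactants: 18 (S)-3-{[3-methoxy-6-(4-methoxybenzyloxy)-5-methylpyrazin-2-yl]methyl}-7-(3-methylbut-2-en-1-yl)indolin-2-one
Product: 19 astepyrazinol B, (S)-3-[(3-methoxy-5-methyl-6-oxo-1,6-dihydropyrazin-2-yl)methyl]-7-(3-methylbut-2-en-1-yl)indolin-2-one
Conditions: TFA/CH2Cl2 (1:9), anisole (10 equiv), 0 °C, short contact; cold NaHCO3 quench
Reagents that add atoms: none
Why: Acidolysis of a PMB lactim ether (SN1 loss of the benzylic cation, trapped by anisole in a Friedel–Crafts alkylation) frees the pyrazinone, the methyl lactim ether cannot ionise, and brief cold acid without base should leave both the prenyl group and the C3 configuration intact.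

**Compound list**

1 | 2-bromoaniline | Nc1ccccc1Br | starting material
2 | 3-chloro-3-methylbut-1-yne | C#CC(C)(C)Cl | starting material
3 | 2-bromo-N-(2-methylbut-3-yn-2-yl)aniline | C#CC(C)(C)Nc1ccccc1Br | intermediate
4 | 2-bromo-N-(2-methylbut-3-en-2-yl)aniline | C=CC(C)(C)Nc1ccccc1Br | intermediate
5 | 2-bromo-6-(3-methylbut-2-en-1-yl)cyclohexa-2,4-dien-1-imine | N=C1C(Br)=CC=CC1CC=C(C)C | intermediate
6 | 2-bromo-6-(3-methylbut-2-en-1-yl)aniline | CC(C)=CCc1cccc(Br)c1N | intermediate
7 | ethynyltrimethylsilane | C#C[Si](C)(C)C | starting material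
8 | 2-(3-methylbut-2-en-1-yl)-6-[(trimethylsilyl)ethynyl]aniline | CC(C)=CCc1cccc(C#C[Si](C)(C)C)c1N | intermediate
9 | 2-ethynyl-6-(3-methylbut-2-en-1-yl)aniline | C#Cc1cccc(CC=C(C)C)c1N | intermediate
10 | 3-methylpyrazin-2(1H)-one | Cc1ncc[nH]c1=O | starting material
11 | 5-bromo-3-methylpyrazin-2(1H)-one | Cc1nc(Br)c[nH]c1=O | intermediate
12 | 5-methoxy-3-methylpyrazin-2(1H)-one | COc1c[nH]c(=O)c(C)n1 | intermediate
13 | 6-bromo-5-methoxy-3-methylpyrazin-2(1H)-one | COc1nc(C)c(=O)[nH]c1Br | intermediate
14 | 2-bromo-3-methoxy-6-[(4-methoxybenzyl)oxy]-5-methylpyrazine | COc1nc(C)c(OCc2ccc(OC)cc2)nc1Br | intermediate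
15 | 2-{[3-methoxy-6-(4-methoxybenzyloxy)-5-methylpyrazin-2-yl]ethynyl}-6-(3-methylbut-2-en-1-yl)aniline | COc1nc(C)c(OCc2ccc(OC)cc2)nc1C#Cc1cccc(CC=C(C)C)c1N | intermediate
16 | carbon monoxide | [C-]#[O+] | starting material
17 | (E)-3-{[3-methoxy-6-(4-methoxybenzyloxy)-5-methylpyrazin-2-yl]methylidene}-7-(3-methylbut-2-en-1-yl)indolin-2-one | COc1nc(C)c(OCc2ccc(OC)cc2)nc1/C=C1/C(=O)Nc2c(CC=C(C)C)cccc21 | intermediate
18 | (S)-3-{[3-methoxy-6-(4-methoxybenzyloxy)-5-methylpyrazin-2-yl]methyl}-7-(3-methylbut-2-en-1-yl)indolin-2-one | COc1nc(C)c(OCc2ccc(OC)cc2)nc1C[C@@H]1C(=O)Nc2c(CC=C(C)C)cccc21 | intermediate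
19 | astepyrazinol B, (S)-3-[(3-methoxy-5-methyl-6-oxo-1,6-dihydropyrazin-2-yl)methyl]-7-(3-methylbut-2-en-1-yl)indolin-2-one | COc1nc(C)c(=O)[nH]c1C[C@@H]1C(=O)Nc2c(CC=C(C)C)cccc21 | target

**Step count**

Total: 13 steps. Longest linear sequence: 9 steps (steps 1–5 and 10–13, from 2-bromoaniline). The pyrazine arm is 4 steps (6–9) before the coupling.

**Steps most likely to fail**

Step 11. What may go wrong: hydropalladation in the wrong sense followed by intermolecular amide formation, attack of the amine on the metal-activated alkyne (cyclisation to an indole), migration of the prenyl double bond by the palladium hydride, or acid-induced loss of the PMB group. The fallback replaces the carbonylation by a Knoevenagel condensation; it sets out from 14 and 6 and returns at 17. Bromine–magnesium exchange on 14 (iPrMgCl·LiCl, THF, −20 °C) and quenching with DMF should give 3-methoxy-6-[(4-methoxybenzyl)oxy]-5-methylpyrazine-2-carbaldehyde F1. Palladium-catalysed coupling of 6 with the Reformatsky reagent BrZnCH2CO2Et (Pd2(dba)3, XPhos, THF, 65 °C) should give ethyl [2-amino-3-(3-methylbut-2-en-1-yl)phenyl]acetate F2, which should lactamise on warming with AcOH in toluene to 7-(3-methylbut-2-en-1-yl)indolin-2-one F3. Piperidine-catalysed condensation of F1 with F3 in EtOH at 60 °C should then give 17; any Z isomer would be separated or equilibrated before step 12.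

Step 12. What may go wrong: poor facial discrimination at C3, competing reduction or migration of the prenyl alkene, or erosion of the labile C3–H centre during the reaction or isolation. The fallback replaces asymmetric catalysis by resolution with recycling; it sets out from 17 and returns at 18. Conjugate reduction of 17 with NaBH4 (THF/MeOH, 0 °C) should give racemic 3-{[3-methoxy-6-(4-methoxybenzyloxy)-5-methylpyrazin-2-yl]methyl}-7-(3-methylbut-2-en-1-yl)indolin-2-one F4. Preparative chromatography on a chiral stationary phase separates 18 from its mirror image, (R)-3-{[3-methoxy-6-(4-methoxybenzyloxy)-5-methylpyrazin-2-yl]methyl}-7-(3-methylbut-2-en-1-yl)indolin-2-one F5. F5 is returned to F4 with a catalytic amount of DBU in toluene, through enolisation of the acidic C3–H, and resolved again.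

Step 7. What may go wrong: sluggish copper-mediated substitution on the electron-rich pyrazinone anion, reductive loss of bromine, or air oxidation of the electron-rich methoxypyrazinone in hot base. The fallback carries out the methoxylation on a neutral O-protected pyrazine; it sets out from 11 and returns at 12. Silver-assisted O-benzylation of 11 (BnBr, Ag2CO3, toluene, 60 °C) should give 2-(benzyloxy)-5-bromo-3-methylpyrazine F6. Palladium-catalysed C–O coupling with methanol (Pd2(dba)3, tBuBrettPhos, Cs2CO3, MeOH, toluene, 80 °C) should give 2-(benzyloxy)-5-methoxy-3-methylpyrazine F7. Hydrogenolysis (H2, Pd/C, EtOAc, rt) then frees 12; no alkene is present at this stage.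

**Further compounds**

F1 | step 11 | 3-methoxy-6-[(4-methoxybenzyl)oxy]-5-methylpyrazine-2-carbaldehyde | COc1nc(C)c(OCc2ccc(OC)cc2)nc1C=O
F2 | step 11 | ethyl [2-amino-3-(3-methylbut-2-en-1-yl)phenyl]acetate | CCOC(=O)Cc1cccc(CC=C(C)C)c1N
F3 | step 11 | 7-(3-methylbut-2-en-1-yl)indolin-2-one | CC(C)=CCc1cccc2CC(=O)Nc12
F4 | step 12 | racemic 3-{[3-methoxy-6-(4-methoxybenzyloxy)-5-methylpyrazin-2-yl]methyl}-7-(3-methylbut-2-en-1-yl)indolin-2-one | COc1nc(C)c(OCc2ccc(OC)cc2)nc1CC1C(=O)Nc2c(CC=C(C)C)cccc21
F5 | step 12 | (R)-3-{[3-methoxy-6-(4-methoxybenzyloxy)-5-methylpyrazin-2-yl]methyl}-7-(3-methylbut-2-en-1-yl)indolin-2-one | COc1nc(C)c(OCc2ccc(OC)cc2)nc1C[C@H]1C(=O)Nc2c(CC=C(C)C)cccc21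
F6 | step 7 | 2-(benzyloxy)-5-bromo-3-methylpyrazine | Cc1nc(Br)cnc1OCc1ccccc1
F7 | step 7 | 2-(benzyloxy)-5-methoxy-3-methylpyrazine | COc1cnc(OCc2ccccc2)c(C)n1
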